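**Retrosynthetic overview**

- Target 11 (2-heptadecyl-6-methoxy-1,4-benzoquinone) comes from phenol 10 by para-oxidation, which installs the C1 oxygen last; 10 comes from diacid 8 and diester 7 by removing two carboxyl groups from C3 and C5.
- Feature used: number the ring from carbonyl C1, which lies between C2 (OMe) and C6 (heptadecyl), then C3–H, C4=O, C5–H. The C6–C1–C2 piece is a three-carbon 1,3-dielectrophile that already bears both substituents, and C3–C4–C5 is an acetone unit whose carbonyl becomes the C4 oxygen.
- Key disconnection: ring bonds C2–C3 and C5–C6, giving acylketene acetal 3 (C6–C1–C2) and dimethyl 3-oxopentanedioate 4 (C3–C4–C5). The carbocycle is the only ring and is formed in this step.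
- 3 comes from stearoyl chloride 1 and 1,1-dimethoxyethene 2 by C-acylation.

Key step: step 2

Remark: the target has no stereocentre and no stereogenic double bond, so no step needs stereocontrol; 1, 2 and 4 are taken as purchased.

**Route**

Step 1
Reactants: 1 stearoyl chloride (octadecanoyl chloride); 2 1,1-dimethoxyethene
Product: 3 1,1-dimethoxyicos-1-en-3-one
Conditions: 2 (2.2 equiv), Et2O, 0 °C to rt, no amine; volatiles removed in vacuo; crystallisation from cold pentane
Reagents that add atoms: none
Why: C-acylation of a ketene O,O-acetal by an acid chloride, in which the nucleophilic CH2 carbon of 2 attacks 1 and a second equivalent of 2 takes up the HCl (ending as methyl acetate and chloromethane), so no amine is present that could dehydrohalogenate 1 to hexadecylketene.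

Step 2
Reactants: 3 1,1-dimethoxyicos-1-en-3-one; 4 dimethyl 3-oxopentanedioate
Product: 7 dimethyl 4-heptadecyl-2-hydroxy-6-methoxybenzene-1,3-dicarboxylate, via open-chain adduct 5 (not isolated), via cyclic aldol 6 (not isolated)
Conditions: 4 (1.2 equiv), NaOMe (2.0 equiv), MeOH/THF, 0 °C then reflux; 1 M HCl work-up
Reagents that add atoms: none
Why: Proposed new method: the sodium enolate of 4 should add to the acetal carbon of the push–pull enone 3 and expel methoxide (addition–elimination, a vinylic substitution) to give 5 and ring bond C2–C3; the remaining active methylene of 5 then attacks the chain ketone in a 6-exo-trig aldol closure to 6 (ring bond C5–C6), and E1cB dehydration followed by enolisation of the C4 carbonyl gives the sodium phenoxide of 7. The closest known reaction type is the base-mediated [3+3] Michael–aldol (Knoevenagel) benzannulation of 3-oxopentanedioates with ynones, β-alkoxyenones and 1,3-dicarbonyl compounds, together with the [3+3] aromatic annulation of α-oxoketene dithioacetals with ketone bis-nucleophiles; new here is an acylketene O,O-acetal as the 1,3-dielectrophile for this nucleophile. The single carbocycle is closed by C–C bond formation in the 6-exo-trig mode, and the C(OMe)=CH geometry needed for closure is reached by equilibration through the delocalised enolate of 5. No stereocentre is created in 7, since the sp3 centres of 6 are transient and vanish on aromatisation. Because 4 is symmetric, the order in which C2–C3 and C5–C6 form does not change the constitution of 7; the selectivity needed is C- over O-cyclisation (lactonisation to a 2-pyranone or hemiketalisation), and NaOMe/MeOH secures it because the O-closed products reopen while dehydration and aromatisation to the chelated phenoxide are irreversible. Only one of the two acetal methoxy groups is lost, and the one that stays sits on C2, so the target's methyl ether is distinguished from the future C4 oxygen without any selective methylation.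

Step 3
Reactants: 7 dimethyl 4-heptadecyl-2-hydroxy-6-methoxybenzene-1,3-dicarboxylate
Product: 8 4-heptadecyl-2-hydroxy-6-methoxybenzene-1,3-dicarboxylic acid
Conditions: KOH (excess), DMSO/H2O, 90 °C, N2; then cold 2 M HCl
Reagents that add atoms: potassium hydroxide, [K+].[OH-]
Why: Saponification (acyl–oxygen cleavage) of both aryl methyl esters, helped by the neighbouring phenoxide as in salicylate hydrolysis and run in hot aqueous DMSO because each ester is flanked by two ortho substituents; the aryl methyl ether and the chain are inert to hydroxide.

Step 4
Reactants: 8 4-heptadecyl-2-hydroxy-6-methoxybenzene-1,3-dicarboxylic acid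
Product: 10 3-heptadecyl-5-methoxyphenol, via mono-acid 9 (not isolated)
Conditions: quinoline, 190 °C, N2, until CO2 evolution ends; dilute HCl wash
Reagents that add atoms: none
Why: Thermal protodecarboxylation, which should be easy because each carboxyl sits on a carbon ortho to the hydroxyl and ortho or para to the methoxy group (resorcylic-acid pattern), so ipso-protonation through the keto tautomer and loss of CO2 are favoured; the order of the two losses is immaterial because both end at 10.

Step 5
Reactants: 10 3-heptadecyl-5-methoxyphenol
Product: 11 2-heptadecyl-6-methoxycyclohexa-2,5-diene-1,4-dione (2-heptadecyl-6-methoxy-1,4-benzoquinone)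
Conditions: Fremy's salt (KSO3)2NO (2.5 equiv), KH2PO4 buffer, acetone/H2O, rt
Reagents that add atoms: Fremy's salt, potassium nitrosodisulfonate (KSO3)2NO, [K+].[K+].[O]N(S(=O)(=O)[O-])S(=O)(=O)[O-]
Why: Teuber oxidation, in which two equivalents of the nitroxyl radical convert a phenol with a free para position into the para-quinone, the new C1 oxygen coming from the reagent; the para carbon between OMe and the chain is the most electron-rich open site, and the reaction is established for 3-alkyl-5-methoxyphenols.

**Compound list**

1 | stearoyl chloride (octadecanoyl chloride) | CCCCCCCCCCCCCCCCCC(Cl)=O | starting material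
2 | 1,1-dimethoxyethene | C=C(OC)OC | starting material
3 | 1,1-dimethoxyicos-1-en-3-one | CCCCCCCCCCCCCCCCCC(=O)C=C(OC)OC | intermediate
4 | dimethyl 3-oxopentanedioate | COC(=O)CC(=O)CC(=O)OC | starting material
5 | open-chain adduct, dimethyl 2-(1-methoxy-3-oxoicos-1-en-1-yl)-3-oxopentanedioate (alkene geometry not fixed, equilibrates through its enolate) | CCCCCCCCCCCCCCCCCC(=O)C=C(OC)C(C(=O)OC)C(=O)CC(=O)OC | intermediate
6 | cyclic aldol, dimethyl 4-heptadecyl-4-hydroxy-6-methoxy-2-oxocyclohex-5-ene-1,3-dicarboxylate (transient mixture of diastereomers, stereocentres unassigned) | COC(=O)C1C(=O)C(C(=O)OC)C(O)(CCCCCCCCCCCCCCCCC)C=C1OC | intermediate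
7 | dimethyl 4-heptadecyl-2-hydroxy-6-methoxybenzene-1,3-dicarboxylate | COC(=O)c1c(O)c(C(=O)OC)c(CCCCCCCCCCCCCCCCC)cc1OC | intermediate
8 | 4-heptadecyl-2-hydroxy-6-methoxybenzene-1,3-dicarboxylic acid | OC(=O)c1c(O)c(C(=O)O)c(CCCCCCCCCCCCCCCCC)cc1OC | intermediate
9 | mono-acid, 6-heptadecyl-2-hydroxy-4-methoxybenzoic acid | OC(=O)c1c(O)cc(OC)cc1CCCCCCCCCCCCCCCCC | intermediate
10 | 3-heptadecyl-5-methoxyphenol | CCCCCCCCCCCCCCCCCc1cc(O)cc(OC)c1 | intermediate
11 | 2-heptadecyl-6-methoxy-1,4-benzoquinone | CCCCCCCCCCCCCCCCCC1=CC(=O)C=C(OC)C1=O | target

**Step count**

Total steps: 5. Longest linear sequence: 5 steps (1 → 3 → 7 → 8 → 10 → 11).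

**Steps most likely to fail**

1. Step 2 (Proposed new method). The vinylic substitution at the donor-stabilised acetal carbon may be slow. Base-mediated self-condensation of 4 and methoxide-induced fragmentation of 3 could then outrun the annulation, or O-cyclisation could drain the adduct before the aldol closure.
Fallback, from 3, rejoining at 9: methyl acetoacetate is silylated (Me3SiCl, Et3N) to methyl 3-(trimethylsilyloxy)but-2-enoate F1. F1 is then converted (LiN(i-Pr)2, Me3SiCl, THF, −78 °C) into 1-methoxy-1,3-bis(trimethylsilyloxy)buta-1,3-diene F2. F2 and 3 are combined with TiCl4 in CH2Cl2 (−78 °C to rt). This is the known Lewis-acid formal [3+3] cyclocondensation of 1,3-bis(silyl enol ethers) with β-alkoxyenones and 3-oxo ketene acetals: conjugate substitution at the acetal carbon, aldol closure at the ketone, then aromatisation. It should give methyl 6-heptadecyl-2-hydroxy-4-methoxybenzoate F3; if the regioisomeric salicylate formed instead, it would lead to the same phenol 10. Saponification of F3 (KOH, aqueous DMSO; HCl) gives acid 9, which is decarboxylated under the conditions of step 4 to 10.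

2. Step 1. The acylated dimethoxycarbenium chloride may collapse by chloride attack at an O-methyl group instead of losing a proton. The product may also condense further with excess ketene acetal, and the acid-labile acetal may hydrolyse during isolation.
Fallback, from 1, rejoining at 3: Friedel–Crafts acylation of 1,1-dichloroethene with 1 (AlCl3, CH2Cl2, 0 °C) gives 1,1,1-trichloroicosan-3-one F4. F4 loses HCl on warming during work-up to give 1,1-dichloroicos-1-en-3-one F5. Two successive addition–eliminations with NaOMe (2.1 equiv, MeOH/THF, 0 °C) replace both vinylic chlorides and give 3.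

3. Step 3. Hydrolysis may stall at the mono-ester stage, because each ester carbonyl is shielded by two ortho substituents and deactivated by conjugation with the ortho phenoxide.
Fallback, from 3, rejoining at 8: the annulation of step 2 is repeated with purchased di-tert-butyl 3-oxopentanedioate (NaH, THF, 0 °C to reflux) to give di-tert-butyl 4-heptadecyl-2-hydroxy-6-methoxybenzene-1,3-dicarboxylate F6. CF3CO2H in CH2Cl2 at rt then removes both tert-butyl groups as 2-methylpropene by alkyl–oxygen cleavage, which needs no attack at the shielded acyl carbons, and gives 8. Any 9 or 10 formed by early loss of CO2 lies further along the same route. This fallback presupposes that the annulation itself works.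

**Further compounds**

F1 | step 2 | methyl 3-(trimethylsilyloxy)but-2-enoate (E/Z mixture) | COC(=O)C=C(C)O[Si](C)(C)C
F2 | step 2 | 1-methoxy-1,3-bis(trimethylsilyloxy)buta-1,3-diene | C=C(O[Si](C)(C)C)C=C(OC)O[Si](C)(C)C
F3 | step 2 | methyl 6-heptadecyl-2-hydroxy-4-methoxybenzoate | COC(=O)c1c(O)cc(OC)cc1CCCCCCCCCCCCCCCCC
F4 | step 1 | 1,1,1-trichloroicosan-3-one | CCCCCCCCCCCCCCCCCC(=O)CC(Cl)(Cl)Cl
F5 | step 1 | 1,1-dichloroicos-1-en-3-one | CCCCCCCCCCCCCCCCCC(=O)C=C(Cl)Cl
F6 | step 3 | di-tert-butyl 4-heptadecyl-2-hydroxy-6-methoxybenzene-1,3-dicarboxylate | CC(C)(C)OC(=O)c1c(O)c(C(=O)OC(C)(C)C)c(CCCCCCCCCCCCCCCCC)cc1OC
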